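The numbers in the tables are simulated for substances that don't exist.

At early times J (monomer) falls faster than G (monomer in chains) rises: at 0.500 min in dawn, J is down by 23.0% and G stands at 9%. The rest of the reacted J goes elsewhere. Q is the initiator and D a further species.

all flasks: Q 1 mol%
- dawn: J 0.17 M; D 0.075 M; run made earlier
- summer: J 0.38 M; D 0.075 M; run made earlier
- midnight: J 0.25 M; D 0.037 M; run made earlier
- amber: J 0.25 M; D 0.0750 M; time 5.0 min
- green: J 0.25 M; D 0.0750 M; time 10 min

| run | time / min | G / % | J / % |
|---|---|---|---|
| dawn | 0.500 | 9 | 77 |
| dawn | 1.33 | 20 | 42 |
| dawn | 2.50 | 29 | 17 |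
| dawn | 4.00 | 38 | 6 |
| summer | 0.500 | 22 | 60 |
| summer | 1.33 | 43 | 25 |
| summer | 2.50 | 56 | 3 |
| summer | 4.00 | 58 | 0 |
| midnight | 0.333 | 9 | 77 |
| midnight | 0.667 | 17 | 60 |
| midnight | 1.50 | 32 | 26 |
| midnight | 4.00 | 51 | 6 |

(readings scatter by 2 percentage points)

- the average divides the monomer in chains by the number of chains begun, living and dead together
- the numbers in the tables scatter with a standard deviation of 2 percentage points
- the earlier runs do not show the number of chains; that part of a forecast is a guess

1. which of the two ends with the longer chains by the average number of monomer units in a chain (chains begun, living or dead) ("neither" if they lie within 10%) (amber / green / neither)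
2. average number of monomer units in a chain (chains begun, living or dead) at the end, amber
3. average number of monomer units in a chain (chains begun, living or dead) at the end, green

1. Let s be the share of reacted J found as G. In dawn, s reads 0.391 at the first reading and 0.404 at the last, so I take it as steady.

2. Extreme one: J goes to G and nowhere else. Each Q begins one chain, and the length is 100, the inverse of the loading. Extreme two: there are no chain ends, so there is no G. The real flask lies between, at length n = s/loading, if each Q begins one chain. That part is my guess.

3. To place it, I assume the G route is proportional to chain ends c = J charge × loading, while the other route ignores them. Then s/(1−s) = f·c. Dawn gives 399 M⁻¹ and summer 363 M⁻¹. Midnight has D at 0.037 M, so I keep to these two runs, which have amber's D. Their mean is 381 M⁻¹. I call it f, the selectivity factor: G route over other route, per molar of chain ends.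

4. Amber and green have f·c = 0.953, so s = 0.488 and the finished length is 48.8.

5. The correction is the unreacted J. Midnight, with the same J charge, gives a decay of 0.703 min⁻¹, which leaves 2.97% at 5.0 min. My lengths are 47.4 for amber and 48.8 for green. That gap of 2.87% is below 10%, so I say neither.

The forecast gives 47 and 48, verdict neither, and warns: “If D transfers chains, both fall, which the runs cannot show”.

The flask gives 49.1 for amber and 49.8 for green, verdict neither.

    X + D → Z (k = 0.00547 M⁻¹ s⁻¹)
    J + X → G + X, rate k2*[X]*[J] (k = 3.26 M⁻¹ s⁻¹)
    J + Q → X + G (k = 0.350 M⁻¹ s⁻¹)
    J → L (k = 0.00690 s⁻¹)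

In green at 10.0 min, J goes to L at 1.1 times the rate at which it goes to G, with G at 49.7% and L at 50.3%. In green X, the living end, stands at 0.00196 M, so J + X → G + X runs at 0.00640 s⁻¹ per unit of J, against 0.00690 s⁻¹ for J → L.

Now a neighbour flask, which is green with Q at 2.5 mol%: f·c is 2.38, so s = 0.704 and the length is 28.2. The computed flask holds G at 69.3% with length 28.3.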